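I began with the easy step: the catalyst leaves the productive reaction as it entered, so its charge folds into a rate constant, and the reaction can be integrated like any second-order condensation with unequal charges.

| flask | starting material | reagent | protic impurity | catalyst | time |
|---|---|---|---|---|---|
| green | 1.0 mM | 1.30 mM | 0.200 mM | 10 µM | 3.0 s |
| red | 1.0 mM | 1.30 mM | 0.300 mM | 10 µM | 3.0 s |
| amber | 1.0 mM | 1.30 mM | 0.400 mM | 10 µM | 3.0 s |
| violet | 1.0 mM | 1.30 mM | 0.600 mM | 10 µM | 3.0 s |
| grey | 1.0 mM | 1.30 mM | 1.00 mM | 10 µM | 3.0 s |

    starting material + reagent + catalyst → catalyst + product (k1 = 2.2 × 10⁷ M⁻² s⁻¹)
    starting material + protic impurity → quenched substrate (k2 = 78 M⁻¹ s⁻¹)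

- "hardly changes" means that all values lie within two and a half points (for a concentration: within two and a half percent of the largest)
- run time (green): 3.0 s

* amount of product at the end, in percent of the starting material charged for green, red, amber, violet, grey, in this order
* the course of these numbers from the first flask to the last (rises, then falls / hardly changes / falls all the way / falls, then rises / rises all the way)

I wrote a and b for starting material and reagent at time t, a° and b° for their charges, and κ for the first constant times the catalyst charge, 220 M⁻¹ s⁻¹. Without the quench, da/dt = −κab and b − a stays at b° − a°, so ln[b a°/(a b°)] = κ(b° − a°)t. Starting material was the limiting reagent of this step. For 3.0 s this reckoning put the ratio inside the logarithm at E = 1.22, so 1 − (b° − a°)/(b°E − a°) came to 48.7 %. I call this Y, the quench-free yield: the product, in percent of the starting material charged, that the productive step makes by the reading when it runs by itself.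

The protic impurity does not appear in Y, so green and its neighbour red share it. They looked nearly alike, differing in impurity, 0.200 mM against 0.300 mM. Both steps are first order in starting material, so the selectivity factor, the productive rate over the quench rate at the start, contains no a. It stood at 18.3 in green and 12.2 in red. I therefore expected red just under green and both under Y, and my reckoning gave no size for the shortfall.

The forecast gave 47.9 %, 47.5 %, 47.2 %, 46.5 % and 45 %, a course that falls all the way, on the ground that “the yield is limited by time rather than by the impurity consuming the substrate”.

The simulation gave 47.9 %, 47.6 %, 47.2 %, 46.5 % and 45.0 %, a course that falls all the way, with a drop of 2.9 percentage points against the 2.5 points that count as hardly changing.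

With the quench taken away, green and grey both stood at 48.7 %, which is Y again, and the change from green to grey went from −2.9 points to 0 points. The shortfall from Y was 0.76 points in green and 3.7 points in grey. Grey held 14.0 % of quenched substrate at the reading, and a quarter of that amount, 3.7 points, was missing from its product.

The rate constants were set for the occasion; what happens was integrated by code.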